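Readings and results were computed for an exercise; scatter was added.

Raising the charge by a factor of 4.07 from the winter run to the dawn run lowered the target at 30.0 min by a factor of 1.24.

| flask | substrate | capture agent | remark | time |
|---|---|---|---|---|
| winter | 0.27 M (in portions, 2) | 0.54 M | run made earlier; portions every 3.0 min |  |
| dawn | 1.1 M (in portions, 2) | 0.54 M | run made earlier; portions every 3.0 min |  |
| flask | 0.54 M (in portions, 2) | 0.540 M | the portions of substrate follow each other after 3.0 min, the first at the start | 40 min |

| run | time / min | target / % | side product B / % |
|---|---|---|---|
| winter | 5.00 | 10.8 | 0.1 |
| winter | 10.0 | 27.3 | 0.4 |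
| winter | 15.0 | 36.7 | 1.0 |
| winter | 20.0 | 40.0 | 0 |
| winter | 25.0 | 42.4 | 2.7 |
| winter | 30.0 | 42.7 | 2.1 |
| dawn | 5.00 | 9.9 | 0 |
| dawn | 10.0 | 23.7 | 0 |
| dawn | 15.0 | 28.0 | 0.7 |
| dawn | 20.0 | 30.8 | 1.8 |
| dawn | 25.0 | 33.0 | 1.2 |
| dawn | 30.0 | 34.3 | 1.1 |

(readings scatter by 0.5 percentage points)

- how much target the flask holds at 40 min, in percent of the substrate charged
- how much side product B the flask holds at 40 min, in percent of the substrate charged
- how much side product A the flask holds at 40 min, in percent of the substrate charged

- percent here means substrate units held: one homo dimer counts as two
- the analysis behind the earlier runs scatters by 0.5 percentage points, standard deviation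
- steps that have been proposed: substrate -> side product A; substrate -> intermediate A; substrate -> intermediate B; intermediate A -> target; intermediate B -> side product B; intermediate B <-> intermediate C; 2 substrate -> homo dimer; capture agent + intermediate A -> trapped intermediate

The new flask's charge lies between the two earlier ones, so at 30.0 min we bracket its target from above by the winter reading, 42.7%, and from below by the dawn reading, 34.3%. To tighten this, note that substrate goes to homo dimer at a rate in its square, but by its other proposed steps in its first power. We therefore take the reciprocal of the target fraction as straight in charge. That gives a charge penalty of 0.691 L mol⁻¹, the rise of the reciprocal target fraction per molar of charge. At 30.0 min the flask's charge then gives 39.5%, which we take as our lower end, as no proposed step takes target away. The flask has 10.0 min more, which is two more reading intervals, so for these we credit it the last step of the winter run plus the last step of the dawn run. That puts the upper end at 41.1%, and both ends carry the scatter of the readings.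

The forecast, which read the fall as “second-order loss to homo dimer competing with first-order channels”, gave 40.5% target, inside our bracket, with 2.5% side product B and 15% side product A.

The flask gives 39.8% target, inside the bracket, with 2.20% side product B and 27.8% side product A.

    substrate → side product A (k = 0.0483 min⁻¹)
    substrate → intermediate A (k = 0.0779 min⁻¹)
    substrate → intermediate B (k = 0.0110 min⁻¹)
    intermediate A → target (k = 0.519 min⁻¹)
    intermediate B → side product B (k = 0.0173 min⁻¹)
    intermediate B ⇌ intermediate C (K = 0.566, k = 0.0227 min⁻¹)
    2 substrate → homo dimer (k = 0.0882 L mol⁻¹ min⁻¹)
    capture agent + intermediate A → trapped intermediate (k = 0.124 L mol⁻¹ min⁻¹)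

The same penalty carries to a neighbouring flask charged with 1.4 M of substrate, beyond the dawn run's charge. From the winter reading at 30.0 min it gives 32.0% target. That neighbour holds 31.4% at 40.0 min, which is 0.6 percentage points less than reckoned. Its homo dimer stands at 37.6%, against 20.6% in the flask.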